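**Plan**

1. Rings are lettered A (2,4,6-trihydroxyphenyl end) to E (3,4,5-trihydroxyphenyl end). Ring C carries its two diaryl-ether oxygens (to ring B and to ring D) on adjacent carbons, with the three hydroxylated carbons on one side of this pair and the only C–H on the other, so both C–O bonds can be made across a 3,4,5-tris(benzyloxy)benzyne.
2. Retrosynthetic cuts, in order: the thirteen O–benzyl bonds; the ring C–O–ring D ether (Ullmann coupling of an ABC phenol with a DE bromide); both ether C–O bonds of ring C in one operation (AB phenoxide adds to the benzyne, the aryl Grignard is borylated and oxidised); the A–O–B ether (Ullmann) and the D–O–E ether (SNAr).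
3. Forward: no ring is formed. All five benzene rings come from 3,4,5-trihydroxybenzaldehyde, 2,4,6-trihydroxybenzaldehyde and 4-bromo-2,6-difluorobenzaldehyde; the formyl groups first activate SNAr or Ullmann steps and are then turned into phenol oxygens by Baeyer–Villiger oxidation.
4. Order of joining: A + B → AB; AB + benzyne C → ABC; E + D → DE; ABC + DE → protected pentamer → target.
5. Stereochemistry: the target has no stereocentre and no hindered axis that needs control.

Key step: step 14

Remark: the three benzaldehydes named above are taken as purchasable, and the diaryl ethers are assumed to rotate freely.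

**Route**

Step 1
Reactants: 1 3,4,5-trihydroxybenzaldehyde
Product: 2 3,4,5-tris(benzyloxy)benzaldehyde
Conditions: BnBr, K2CO3, DMF, 60 °C, argon
Reagents that add atoms: benzyl bromide, BrCc1ccccc1
Why: Williamson etherification of the three phenoxides with a benzylic bromide is fast in DMF and the non-enolisable aldehyde is inert to K2CO3.

Step 2
Reactants: 2 3,4,5-tris(benzyloxy)benzaldehyde
Product: 4 3,4,5-tris(benzyloxy)phenol, via 3,4,5-tris(benzyloxy)phenyl formate 3 (not isolated)
Conditions: mCPBA, CH2Cl2, 0 °C → rt; then K2CO3 (cat.), MeOH, rt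
Reagents that add atoms: mCPBA (3-chloroperoxybenzoic acid), OOC(=O)c1cccc(Cl)c1
Why: Baeyer–Villiger oxidation in which the para-benzyloxy-activated aryl group migrates in the Criegee intermediate to give formate 3, which is transesterified to the phenol without touching the benzyl ethers.

Step 3
Reactants: 4 3,4,5-tris(benzyloxy)phenol
Product: 5 3,4,5-tris(benzyloxy)-2-iodophenol
Conditions: NIS (1.0 equiv), CH2Cl2, −20 °C → 0 °C
Reagents that add atoms: N-iodosuccinimide, O=C1CCC(=O)N1I
Why: Electrophilic aromatic iodination of a strongly activated phenol whose only two ring hydrogens are equivalent and ortho to the hydroxyl, so one equivalent of reagent at low temperature should stop at the mono-iodide.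

Step 4
Reactants: 5 3,4,5-tris(benzyloxy)-2-iodophenol
Product: 6 3,4,5-tris(benzyloxy)-2-iodophenyl 4-chlorobenzenesulfonate (aryne precursor)
Conditions: 4-ClC6H4SO2Cl, Et3N, DMAP (cat.), CH2Cl2, 0 °C → rt
Reagents that add atoms: 4-chlorobenzenesulfonyl chloride, O=S(=O)(Cl)c1ccc(Cl)cc1
Why: DMAP-catalysed O-sulfonylation of the phenol installs the leaving group for later aryne formation, and neither the iodide nor the benzyl ethers react.

Step 5
Reactants: 4 3,4,5-tris(benzyloxy)phenol; 7 4-bromo-2,6-difluorobenzaldehyde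
Product: 8 4-bromo-2-fluoro-6-[3,4,5-tris(benzyloxy)phenoxy]benzaldehyde
Conditions: K2CO3, DMF, 50 °C (7 in slight excess)
Reagents that add atoms: none
Why: Nucleophilic aromatic substitution (addition–elimination) of a fluoride ortho to the formyl group by the phenoxide of 4; the new aryloxy donor slows a second substitution and bromide is a far poorer nucleofuge.

Step 6
Reactants: 8 4-bromo-2-fluoro-6-[3,4,5-tris(benzyloxy)phenoxy]benzaldehyde
Product: 9 2-(benzyloxy)-4-bromo-6-[3,4,5-tris(benzyloxy)phenoxy]benzaldehyde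
Conditions: BnOH, NaH, THF, 0 °C → rt
Reagents that add atoms: benzyl alcohol, OCc1ccccc1
Why: Second nucleophilic aromatic substitution, by sodium benzyloxide at the remaining ortho fluorine, which is displaced much more readily than the aryloxy or bromo substituent.

Step 7
Reactants: 9 2-(benzyloxy)-4-bromo-6-[3,4,5-tris(benzyloxy)phenoxy]benzaldehyde
Product: 11 2-(benzyloxy)-4-bromo-6-[3,4,5-tris(benzyloxy)phenoxy]phenol, via aryl formate 10 (not isolated)
Conditions: mCPBA, CH2Cl2, 0 °C → rt; then K2CO3 (cat.), MeOH, rt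
Reagents that add atoms: mCPBA (3-chloroperoxybenzoic acid), OOC(=O)c1cccc(Cl)c1
Why: Baeyer–Villiger oxidation of a 2,6-dioxygenated benzaldehyde, in which the electron-rich aryl group migrates in preference to hydride, followed by methanolysis of formate 10.

Step 8
Reactants: 11 2-(benzyloxy)-4-bromo-6-[3,4,5-tris(benzyloxy)phenoxy]phenol
Product: 12 1,2-bis(benzyloxy)-5-bromo-3-[3,4,5-tris(benzyloxy)phenoxy]benzene (DE bromide)
Conditions: BnBr, K2CO3, DMF, 50 °C
Reagents that add atoms: benzyl bromide, BrCc1ccccc1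
Why: Williamson benzylation of the phenoxide, with the aryl bromide and the diaryl ether inert.

Step 9
Reactants: 13 2,4,6-trihydroxybenzaldehyde
Product: 14 2,4,6-tris(benzyloxy)benzaldehyde
Conditions: BnBr (excess), K2CO3, DMF, 70 °C, argon
Reagents that add atoms: benzyl bromide, BrCc1ccccc1
Why: Williamson etherification in which the formyl group lowers the carbon nucleophilicity of the phloroglucinol ring, so that O-benzylation should prevail over C-benzylation, the hydrogen-bonded ortho hydroxyls reacting on warming.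

Step 10
Reactants: 14 2,4,6-tris(benzyloxy)benzaldehyde
Product: 16 2,4,6-tris(benzyloxy)phenol, via 2,4,6-tris(benzyloxy)phenyl formate 15 (not isolated)
Conditions: mCPBA (1.1 equiv), CH2Cl2, 0 °C; then K2CO3 (cat.), MeOH, rt, argon
Reagents that add atoms: mCPBA (3-chloroperoxybenzoic acid), OOC(=O)c1cccc(Cl)c1
Why: Baeyer–Villiger oxidation of a 2,4,6-trialkoxybenzaldehyde, where aryl migration is strongly favoured, run with little excess peracid at 0 °C to spare the electron-rich ring, then methanolysis of formate 15.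

Step 11
Reactants: 7 4-bromo-2,6-difluorobenzaldehyde
Product: 17 2,6-bis(benzyloxy)-4-bromobenzaldehyde
Conditions: BnOH (2.2 equiv), NaH, THF–DMF, 0 °C → 50 °C
Reagents that add atoms: benzyl alcohol, OCc1ccccc1
Why: Double nucleophilic aromatic substitution of both ortho fluorines by sodium benzyloxide, the usual way from 2,6-difluorobenzaldehydes to 2,6-dialkoxybenzaldehydes, with the para bromide retained.

Step 12
Reactants: 16 2,4,6-tris(benzyloxy)phenol; 17 2,6-bis(benzyloxy)-4-bromobenzaldehyde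
Product: 18 2,6-bis(benzyloxy)-4-[2,4,6-tris(benzyloxy)phenoxy]benzaldehyde
Conditions: CuI (10 mol%), picolinic acid (20 mol%), K3PO4, DMSO, 90 °C, argon
Reagents that add atoms: none
Why: Ullmann diaryl ether synthesis with the CuI/picolinic acid system, which tolerates doubly ortho-substituted phenols, at an unhindered aryl bromide activated by the para formyl group.

Step 13
Reactants: 18 2,6-bis(benzyloxy)-4-[2,4,6-tris(benzyloxy)phenoxy]benzaldehyde
Product: 20 2,6-bis(benzyloxy)-4-[2,4,6-tris(benzyloxy)phenoxy]phenol (AB phenol), via AB aryl formate 19 (not isolated)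
Conditions: mCPBA (1.1 equiv), CH2Cl2, 0 °C; then K2CO3 (cat.), MeOH, rt, argon
Reagents that add atoms: mCPBA (3-chloroperoxybenzoic acid), OOC(=O)c1cccc(Cl)c1
Why: Baeyer–Villiger oxidation of the aldehyde flanked by two benzyloxy groups (aryl migration) and methanolysis of formate 19 unveil the ring B hydroxyl between the two benzyloxy groups.

Step 14
Reactants: 20 AB phenol; 6 3,4,5-tris(benzyloxy)-2-iodophenyl 4-chlorobenzenesulfonate
Product: 26 2,3,4-tris(benzyloxy)-6-{2,6-bis(benzyloxy)-4-[2,4,6-tris(benzyloxy)phenoxy]phenoxy}phenol (ABC phenol), via chloromagnesium phenoxide 21 (not isolated), via magnesiated aryl sulfonate 22 (not isolated), via 3,4,5-tris(benzyloxy)benzyne 23 (not isolated), via aryl Grignard adduct 24 (not isolated), via dimethyl arylboronate 25 (not isolated)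
Conditions: 20 (1.3 equiv), i-PrMgCl·LiCl, THF, 0 °C; then 6, i-PrMgCl·LiCl, −78 °C → rt; B(OMe)3, −78 °C → rt; 30% H2O2, aq NaOH, 0 °C
Reagents that add atoms: hydrogen peroxide, OO
Why: Proposed new method: i-PrMgCl·LiCl turns phenol 20 into magnesium phenoxide 21 and, at −78 °C, exchanges the iodine of 6 for magnesium to give 22, which on warming expels magnesium 4-chlorobenzenesulfonate to release benzyne 23, whose strained triple bond is attacked by the phenoxide oxygen to give aryl Grignard 24. The closest known reaction type is the addition of magnesium thiolates and magnesium amides to arynes released from 2-magnesiated aryl sulfonates, followed by electrophilic quench of the resulting aryl Grignard; an oxygen nucleophile combined with a borylation–oxidation quench has not been shown. No ring is closed and no stereocentre is formed. The selectivity needed is attack at the aryne carbon next to the ring C–H: the benzyloxy group beside the other aryne carbon polarises and distorts the triple bond so that the nucleophile enters at the remote, less hindered carbon and the carbanion develops next to the inductively stabilising, magnesium-chelating oxygen. Carbon arylation of the ambident phenoxide is blocked because both ortho positions and the para position of ring B are substituted, and the ether between two benzyloxy groups is formed by addition to a triple bond, which is little affected by ortho substituents. Grignard 24 is borylated by B(OMe)3 to 25 and oxidised by alkaline H2O2 with aryl shift from boron to oxygen, which sets the second oxygen of ring C as a free hydroxyl.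

Step 15
Reactants: 26 ABC phenol; 12 DE bromide
Product: 27 1,2,3-tris(benzyloxy)-4-{3,4-bis(benzyloxy)-5-[3,4,5-tris(benzyloxy)phenoxy]phenoxy}-5-{2,6-bis(benzyloxy)-4-[2,4,6-tris(benzyloxy)phenoxy]phenoxy}benzene (tridecabenzyl ether of the target)
Conditions: CuI (20 mol%), picolinic acid (40 mol%), K3PO4, DMSO, 100 °C, argon
Reagents that add atoms: none
Why: Ullmann diaryl ether synthesis between the hindered phenol and an aryl bromide whose reacting carbon is flanked only by hydrogens, under ligand conditions developed for ortho-substituted phenols.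

Step 16
Reactants: 27 tridecabenzyl ether of the target
Product: 28 4-[3,4-dihydroxy-5-(3,4,5-trihydroxyphenoxy)phenoxy]-5-[2,6-dihydroxy-4-(2,4,6-trihydroxyphenoxy)phenoxy]benzene-1,2,3-triol (CNP0154768.0)
Conditions: H2 (1 atm), 10% Pd/C (palladium metal on carbon), THF–MeOH, rt; filtration and concentration under argon
Reagents that add atoms: none
Why: Catalytic hydrogenolysis cleaves all thirteen benzyl ethers, while the diaryl ether bonds are stable and no other reducible group is present.

**Compound list**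

1 | 3,4,5-trihydroxybenzaldehyde | O=Cc1cc(O)c(O)c(O)c1 | starting material
2 | 3,4,5-tris(benzyloxy)benzaldehyde | O=Cc1cc(OCc7ccccc7)c(OCc7ccccc7)c(OCc7ccccc7)c1 | intermediate
3 | 3,4,5-tris(benzyloxy)phenyl formate (not isolated) | O=COc1cc(OCc7ccccc7)c(OCc7ccccc7)c(OCc7ccccc7)c1 | intermediate
4 | 3,4,5-tris(benzyloxy)phenol | Oc1cc(OCc7ccccc7)c(OCc7ccccc7)c(OCc7ccccc7)c1 | intermediate
5 | 3,4,5-tris(benzyloxy)-2-iodophenol | Oc1cc(OCc7ccccc7)c(OCc7ccccc7)c(OCc7ccccc7)c1I | intermediate
6 | 3,4,5-tris(benzyloxy)-2-iodophenyl 4-chlorobenzenesulfonate | Ic1c(OCc7ccccc7)c(OCc7ccccc7)c(OCc7ccccc7)cc1OS(=O)(=O)c8ccc(Cl)cc8 | intermediate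
7 | 4-bromo-2,6-difluorobenzaldehyde | O=Cc1c(F)cc(Br)cc1F | starting material
8 | 4-bromo-2-fluoro-6-[3,4,5-tris(benzyloxy)phenoxy]benzaldehyde | O=Cc1c(F)cc(Br)cc1Oc2cc(OCc7ccccc7)c(OCc7ccccc7)c(OCc7ccccc7)c2 | intermediate
9 | 2-(benzyloxy)-4-bromo-6-[3,4,5-tris(benzyloxy)phenoxy]benzaldehyde | O=Cc1c(OCc7ccccc7)cc(Br)cc1Oc2cc(OCc7ccccc7)c(OCc7ccccc7)c(OCc7ccccc7)c2 | intermediate
10 | 2-(benzyloxy)-4-bromo-6-[3,4,5-tris(benzyloxy)phenoxy]phenyl formate (not isolated) | O=COc1c(OCc7ccccc7)cc(Br)cc1Oc2cc(OCc7ccccc7)c(OCc7ccccc7)c(OCc7ccccc7)c2 | intermediate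
11 | 2-(benzyloxy)-4-bromo-6-[3,4,5-tris(benzyloxy)phenoxy]phenol | Oc1c(OCc7ccccc7)cc(Br)cc1Oc2cc(OCc7ccccc7)c(OCc7ccccc7)c(OCc7ccccc7)c2 | intermediate
12 | 1,2-bis(benzyloxy)-5-bromo-3-[3,4,5-tris(benzyloxy)phenoxy]benzene (DE bromide) | Brc1cc(OCc7ccccc7)c(OCc7ccccc7)c(Oc2cc(OCc7ccccc7)c(OCc7ccccc7)c(OCc7ccccc7)c2)c1 | intermediate
13 | 2,4,6-trihydroxybenzaldehyde | O=Cc1c(O)cc(O)cc1O | starting material
14 | 2,4,6-tris(benzyloxy)benzaldehyde | O=Cc1c(OCc7ccccc7)cc(OCc7ccccc7)cc1OCc7ccccc7 | intermediate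
15 | 2,4,6-tris(benzyloxy)phenyl formate (not isolated) | O=COc1c(OCc7ccccc7)cc(OCc7ccccc7)cc1OCc7ccccc7 | intermediate
16 | 2,4,6-tris(benzyloxy)phenol | Oc1c(OCc7ccccc7)cc(OCc7ccccc7)cc1OCc7ccccc7 | intermediate
17 | 2,6-bis(benzyloxy)-4-bromobenzaldehyde | O=Cc1c(OCc7ccccc7)cc(Br)cc1OCc7ccccc7 | intermediate
18 | 2,6-bis(benzyloxy)-4-[2,4,6-tris(benzyloxy)phenoxy]benzaldehyde | O=Cc1c(OCc7ccccc7)cc(Oc2c(OCc7ccccc7)cc(OCc7ccccc7)cc2OCc7ccccc7)cc1OCc7ccccc7 | intermediate
19 | 2,6-bis(benzyloxy)-4-[2,4,6-tris(benzyloxy)phenoxy]phenyl formate (not isolated) | O=COc1c(OCc7ccccc7)cc(Oc2c(OCc7ccccc7)cc(OCc7ccccc7)cc2OCc7ccccc7)cc1OCc7ccccc7 | intermediate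
20 | 2,6-bis(benzyloxy)-4-[2,4,6-tris(benzyloxy)phenoxy]phenol (AB phenol) | Oc1c(OCc7ccccc7)cc(Oc2c(OCc7ccccc7)cc(OCc7ccccc7)cc2OCc7ccccc7)cc1OCc7ccccc7 | intermediate
21 | chloromagnesium phenoxide of the AB phenol (not isolated) | Cl[Mg]Oc1c(OCc7ccccc7)cc(Oc2c(OCc7ccccc7)cc(OCc7ccccc7)cc2OCc7ccccc7)cc1OCc7ccccc7 | intermediate
22 | 3,4,5-tris(benzyloxy)-2-(chloromagnesio)phenyl 4-chlorobenzenesulfonate (not isolated) | Cl[Mg]c1c(OCc7ccccc7)c(OCc7ccccc7)c(OCc7ccccc7)cc1OS(=O)(=O)c8ccc(Cl)cc8 | intermediate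
23 | 3,4,5-tris(benzyloxy)benzyne (not isolated) | C1#CC(OCc7ccccc7)=C(OCc7ccccc7)C(OCc7ccccc7)=C1 | intermediate
24 | 2-aryloxy-6-benzyloxy aryl Grignard adduct of 21 and 23 (not isolated) | Cl[Mg]c1c(OCc7ccccc7)c(OCc7ccccc7)c(OCc7ccccc7)cc1Oc2c(OCc7ccccc7)cc(Oc3c(OCc7ccccc7)cc(OCc7ccccc7)cc3OCc7ccccc7)cc2OCc7ccccc7 | intermediate
25 | dimethyl arylboronate from 24 (not isolated) | COB(OC)c1c(OCc7ccccc7)c(OCc7ccccc7)c(OCc7ccccc7)cc1Oc2c(OCc7ccccc7)cc(Oc3c(OCc7ccccc7)cc(OCc7ccccc7)cc3OCc7ccccc7)cc2OCc7ccccc7 | intermediate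
26 | 2,3,4-tris(benzyloxy)-6-{2,6-bis(benzyloxy)-4-[2,4,6-tris(benzyloxy)phenoxy]phenoxy}phenol (ABC phenol) | Oc1c(OCc7ccccc7)c(OCc7ccccc7)c(OCc7ccccc7)cc1Oc2c(OCc7ccccc7)cc(Oc3c(OCc7ccccc7)cc(OCc7ccccc7)cc3OCc7ccccc7)cc2OCc7ccccc7 | intermediate
27 | tridecabenzyl ether of the target | O(c1c(OCc7ccccc7)c(OCc7ccccc7)c(OCc7ccccc7)cc1Oc2c(OCc7ccccc7)cc(Oc3c(OCc7ccccc7)cc(OCc7ccccc7)cc3OCc7ccccc7)cc2OCc7ccccc7)c4cc(OCc7ccccc7)c(OCc7ccccc7)c(Oc5cc(OCc7ccccc7)c(OCc7ccccc7)c(OCc7ccccc7)c5)c4 | intermediate
28 | CNP0154768.0, 4-[3,4-dihydroxy-5-(3,4,5-trihydroxyphenoxy)phenoxy]-5-[2,6-dihydroxy-4-(2,4,6-trihydroxyphenoxy)phenoxy]benzene-1,2,3-triol | Oc1cc(O)c(Oc2cc(O)c(Oc3cc(O)c(O)c(O)c3Oc3cc(O)c(O)c(Oc4cc(O)c(O)c(O)c4)c3)c(O)c2)c(O)c1 | target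

**Step count and risks**

Total step count: 16. Longest linear sequence: 8 steps (1 → 2 → 4 → 8 → 9 → 11 → 12 → 27 → 28).

Steps most likely to fail:

1. Step 14 (proposed new method). The aggregated, hindered magnesium phenoxide may add too slowly, so that the benzyne is consumed by the magnesiated sulfonate or by the exchange reagent; the crowded aryl Grignard may also be protonated before it is borylated. The fallback uses known reactions and installs the two oxygens of ring C one after the other. It sets out from 4 and 20 and returns at 26. Magnesium-mediated ortho-formylation of phenol 4 (MgCl2, Et3N, paraformaldehyde, MeCN, reflux) should give 2,3,4-tris(benzyloxy)-6-hydroxybenzaldehyde F1. Tf2O and pyridine in CH2Cl2 convert it into 3,4,5-tris(benzyloxy)-2-formylphenyl trifluoromethanesulfonate F2. Palladium-catalysed C–O coupling of the Buchwald–Hartwig type between F2 and phenol 20 (Pd(OAc)2, 2-di-tert-butylphosphino-2′,4′,6′-triisopropylbiphenyl, K3PO4, toluene, 100 °C) gives 2,3,4-tris(benzyloxy)-6-{2,6-bis(benzyloxy)-4-[2,4,6-tris(benzyloxy)phenoxy]phenoxy}benzaldehyde F3. Baeyer–Villiger oxidation with mCPBA leads to 2,3,4-tris(benzyloxy)-6-{2,6-bis(benzyloxy)-4-[2,4,6-tris(benzyloxy)phenoxy]phenoxy}phenyl formate F4, and methanolysis (K2CO3, MeOH) gives 26.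

2. Step 15. Copper-mediated C–O bond formation may be slow at a phenoxide flanked by an aryloxy and a benzyloxy group, with reductive loss of bromine from 12 and oxidation of the phenol as competing processes. The fallback changes the DE partner from electrophile to nucleophile and couples oxidatively at room temperature. It sets out from 12 and returns at 27. Bromine–lithium exchange on 12 (n-BuLi, THF, −78 °C), quench with B(Oi-Pr)3 and mild acidic work-up give {3,4-bis(benzyloxy)-5-[3,4,5-tris(benzyloxy)phenoxy]phenyl}boronic acid F5. Chan–Lam coupling of F5 with phenol 26 (Cu(OAc)2, pyridine, 4 Å molecular sieves, CH2Cl2, air, rt) should give 27.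

3. Step 12. The electron-rich phenoxide of 16 may be degraded oxidatively under hot, basic copper conditions, and coupling at the doubly ortho-substituted oxygen may be slow. The fallback forms the A–O–B ether without metal and introduces the ring B benzyl ethers afterwards. It sets out from 16 and returns at 18. Phenol 16 and commercial 2,4,6-trifluorobenzaldehyde (K2CO3, DMSO, rt → 50 °C) should react by nucleophilic aromatic substitution at the para fluorine, the less hindered site for a bulky phenoxide in a dipolar solvent, to give 2,6-difluoro-4-[2,4,6-tris(benzyloxy)phenoxy]benzaldehyde F6. Both ortho fluorines of F6 are then displaced with BnOH and NaH in THF–DMF, as in step 11, to give 18.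

**Further compounds**

F1 | step 14 | 2,3,4-tris(benzyloxy)-6-hydroxybenzaldehyde | O=Cc1c(O)cc(OCc7ccccc7)c(OCc7ccccc7)c1OCc7ccccc7
F2 | step 14 | 3,4,5-tris(benzyloxy)-2-formylphenyl trifluoromethanesulfonate | O=Cc1c(OS(=O)(=O)C(F)(F)F)cc(OCc7ccccc7)c(OCc7ccccc7)c1OCc7ccccc7
F3 | step 14 | 2,3,4-tris(benzyloxy)-6-{2,6-bis(benzyloxy)-4-[2,4,6-tris(benzyloxy)phenoxy]phenoxy}benzaldehyde | O=Cc1c(Oc2c(OCc7ccccc7)cc(Oc3c(OCc7ccccc7)cc(OCc7ccccc7)cc3OCc7ccccc7)cc2OCc7ccccc7)cc(OCc7ccccc7)c(OCc7ccccc7)c1OCc7ccccc7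
F4 | step 14 | 2,3,4-tris(benzyloxy)-6-{2,6-bis(benzyloxy)-4-[2,4,6-tris(benzyloxy)phenoxy]phenoxy}phenyl formate | O=COc1c(Oc2c(OCc7ccccc7)cc(Oc3c(OCc7ccccc7)cc(OCc7ccccc7)cc3OCc7ccccc7)cc2OCc7ccccc7)cc(OCc7ccccc7)c(OCc7ccccc7)c1OCc7ccccc7
F5 | step 15 | {3,4-bis(benzyloxy)-5-[3,4,5-tris(benzyloxy)phenoxy]phenyl}boronic acid | OB(O)c1cc(OCc7ccccc7)c(OCc7ccccc7)c(Oc2cc(OCc7ccccc7)c(OCc7ccccc7)c(OCc7ccccc7)c2)c1
F6 | step 12 | 2,6-difluoro-4-[2,4,6-tris(benzyloxy)phenoxy]benzaldehyde | O=Cc1c(F)cc(Oc2c(OCc7ccccc7)cc(OCc7ccccc7)cc2OCc7ccccc7)cc1F
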